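**Strategy.** The trans-2-aryl-3-aroyl-2,3-dihydrobenzofuran is traced back to a 2,4-diaryl-2H-chromene in which the future ketone carbon is still ring atom C4 of a six-membered pyran. Oxidation with a trivalent iodine reagent shifts the fused arene carbon (C4a, later C3a) from C4 to C3 and expels C4 as the exocyclic aroyl C=O. The step exploits the fact that this carbonyl carbon and arene carbon C3a are both bonded to C3 of the dihydrofuran ring (O1–C2–C3–C3a–C7a): the pyran contracts to this ring, the ketone appears, and the 2,3-trans relationship follows from C2, set earlier by asymmetric conjugate arylation of 6-bromochromone. A Heck coupling and MOM removal complete the chalcone.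

Key step: step 5

Remark: the target descriptors correspond to (2R,3R), the 2,3-trans isomer. It is assumed that (S)-t-BuPyOx gives the (2R)-flavanone, by analogy with cyclic enones; the (R)-ligand is taken instead should the first batch show the opposite sense.

**Step 1**
Reactants: 1 4-bromobenzene-1,3-diol
Product: 2 1-bromo-2,4-bis(methoxymethoxy)benzene
Conditions: NaH (2.4 equiv), MOMCl (2.4 equiv), DMF, 0 °C to rt
Reagents that add atoms: chloromethyl methyl ether, COCCl
Why: Williamson-type O-alkylation of both phenoxides with the reactive α-chloro ether gives the bis-MOM ether, which tolerates the later organolithium, Grignard, palladium and iodane steps; no stereocenter is involved.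

**Step 2**
Reactants: 2 1-bromo-2,4-bis(methoxymethoxy)benzene; 3 N-methoxy-N-methylprop-2-enamide
Product: 5 1-[2,4-bis(methoxymethoxy)phenyl]prop-2-en-1-one, via aryllithium 4 (not isolated)
Conditions: n-BuLi (0.98 equiv), THF, −78 °C; then 3, THF, −78 °C; inverse quench into cold 1 M aq. HCl
Reagents that add atoms: none
Why: Bromine–lithium exchange gives the aryllithium, stabilised by the ortho MOM oxygen, and in the Weinreb ketone synthesis it adds once to the amide to give a chelated tetrahedral adduct, which releases the vinyl ketone only on the cold acidic quench, where the liberated amine is protonated and cannot add back to the enone.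

**Step 3**
Reactants: 6 6-bromo-4H-chromen-4-one; 7 [4-(methoxymethoxy)phenyl]boronic acid
Product: 8 (2R)-6-bromo-2-[4-(methoxymethoxy)phenyl]-2,3-dihydro-4H-chromen-4-one
Conditions: Pd(OCOCF3)2 (5 mol %), (S)-t-BuPyOx (6 mol %), NH4PF6 (30 mol %), H2O (5 equiv), ClCH2CH2Cl, 60 °C
Reagents that add atoms: none
Why: Asymmetric conjugate addition of an arylboronic acid to a chromone under cationic divalent palladium/pyridine-oxazoline catalysis, in which the tert-butyl group of the ligand shields one face of C2=C3 during the enantio-determining carbopalladation and so sets C2 as R, and in which no zerovalent palladium arises, so the C–Br bond should survive.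

**Step 4**
Reactants: 8 (2R)-6-bromo-2-[4-(methoxymethoxy)phenyl]-2,3-dihydro-4H-chromen-4-one; 2 1-bromo-2,4-bis(methoxymethoxy)benzene
Product: 11 (2R)-6-bromo-4-[2,4-bis(methoxymethoxy)phenyl]-2-[4-(methoxymethoxy)phenyl]-2H-chromene, via arylmagnesium bromide 9 (not isolated), via tertiary carbinol 10 (not isolated)
Conditions: 2, Mg, I2 (cat.), THF, 45 °C; then 8, THF, −20 to 0 °C; H2O quench; crude carbinol, PPTS (10 mol %), toluene, 50 °C
Reagents that add atoms: none
Why: Grignard 1,2-addition of the less basic magnesium reagent to the chromanone carbonyl, which leaves the aryl bromide of 8 alone, followed by acid-catalysed E1 dehydration of the doubly benzylic tertiary carbinol, whose only β-hydrogens are on C3, should give the C3=C4 alkene from both C4 epimers while C2 is untouched.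

**Step 5**
Reactants: 11 (2R)-6-bromo-4-[2,4-bis(methoxymethoxy)phenyl]-2-[4-(methoxymethoxy)phenyl]-2H-chromene
Product: 12 [(2R,3R)-5-bromo-2-[4-(methoxymethoxy)phenyl]-2,3-dihydro-1-benzofuran-3-yl][2,4-bis(methoxymethoxy)phenyl]methanone
Conditions: PhI(OH)OTs (1.1 equiv), MeCN/H2O (9:1), 0 °C; aq. NaHCO3
Reagents that add atoms: water (source of the carbonyl oxygen), O
Why: Proposed new method: the electrophilic trivalent iodine unit adds to C3 of the electron-rich C3=C4 bond on the face anti to the C2 aryl group while water captures the doubly benzylic C4 cation; the C3–I bond, equatorial like the C2 aryl group, then lies antiperiplanar to the C4–C4a ring bond, and C4a shifts from C4 to C3 with loss of iodobenzene as the C4 hydroxyl collapses to the ketone. The closest known reaction types are the ring contraction of 1,2-dihydronaphthalenes to indanes with the same reagent, the 1,2-aryl shift of 1,1-diarylalkenes to deoxybenzoins and the oxidative contraction of flavanones to dihydrobenzofuran-3-carboxylates, none of which has been shown on a 2,4-diaryl-2H-chromene. The five-membered ring O1–C2–C3–C3a–C7a is closed by this 1,2-shift through a spiro-phenonium-like transition state (formally a 3-exo-tet displacement at C3), not by a cyclization, so the six-membered pyran loses C4 to the exocyclic ketone. C2 is carried over unchanged and controls C3: anti addition followed by migration with inversion places the aroyl group trans to the C2 aryl group, and because C3–H is alpha to the new ketone any cis isomer should epimerise to the more stable trans compound. The step needs migration of ring carbon C4a rather than of the exocyclic 2,4-dialkoxyphenyl group or epoxide closure; the equatorial C2 aryl group favours the conformer in which only the ring bond is antiperiplanar to the leaving group, and the ortho oxygen O1 makes C4a an electron-rich migrating carbon.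

**Step 6**
Reactants: 12 [(2R,3R)-5-bromo-2-[4-(methoxymethoxy)phenyl]-2,3-dihydro-1-benzofuran-3-yl][2,4-bis(methoxymethoxy)phenyl]methanone; 5 1-[2,4-bis(methoxymethoxy)phenyl]prop-2-en-1-one
Product: 13 (E)-1-[2,4-bis(methoxymethoxy)phenyl]-3-[(2R,3R)-3-[2,4-bis(methoxymethoxy)benzoyl]-2-[4-(methoxymethoxy)phenyl]-2,3-dihydro-1-benzofuran-5-yl]prop-2-en-1-one
Conditions: Pd[P(t-Bu)3]2 (5 mol %), Cy2NMe (1.5 equiv), BHT (trace), 1,4-dioxane, 70 °C
Reagents that add atoms: none
Why: Mizoroki–Heck reaction: oxidative addition of zerovalent palladium carrying a bulky electron-rich phosphine into the electron-rich aryl bromide, syn carbopalladation of the vinyl ketone and syn β-hydride elimination should give the E-enone, while the hindered amine base leaves both stereocenters alone (epimerisation at C3 would in any case return the trans isomer).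

**Step 7**
Reactants: 13 (E)-1-[2,4-bis(methoxymethoxy)phenyl]-3-[(2R,3R)-3-[2,4-bis(methoxymethoxy)benzoyl]-2-[4-(methoxymethoxy)phenyl]-2,3-dihydro-1-benzofuran-5-yl]prop-2-en-1-one
Product: 14 (E)-1-(2,4-dihydroxyphenyl)-3-[(2R,3R)-3-(2,4-dihydroxybenzoyl)-2-(4-hydroxyphenyl)-2,3-dihydro-1-benzofuran-5-yl]prop-2-en-1-one
Conditions: 3 M aq. HCl, MeOH/THF, 50 °C
Reagents that add atoms: none
Why: Acid-catalysed transacetalisation of the five aryl MOM acetals to methanol (acetal cleavage) should free all phenols under conditions mild enough for the E-enone and the benzylic C2–O bond, and no stereocenter is touched.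

**Compound list**
1 | 4-bromobenzene-1,3-diol | Oc1ccc(Br)c(O)c1 | starting material
2 | 1-bromo-2,4-bis(methoxymethoxy)benzene | COCOc1ccc(Br)c(OCOC)c1 | intermediate
3 | N-methoxy-N-methylprop-2-enamide | C=CC(=O)N(C)OC | starting material
4 | [2,4-bis(methoxymethoxy)phenyl]lithium | COCOc1ccc([Li])c(OCOC)c1 | intermediate
5 | 1-[2,4-bis(methoxymethoxy)phenyl]prop-2-en-1-one | C=CC(=O)c1ccc(OCOC)cc1OCOC | intermediate
6 | 6-bromo-4H-chromen-4-one | O=c1ccoc2ccc(Br)cc12 | starting material
7 | [4-(methoxymethoxy)phenyl]boronic acid | COCOc1ccc(B(O)O)cc1 | starting material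
8 | (2R)-6-bromo-2-[4-(methoxymethoxy)phenyl]-2,3-dihydro-4H-chromen-4-one | O=C1C[C@H](c2ccc(OCOC)cc2)Oc2ccc(Br)cc21 | intermediate
9 | [2,4-bis(methoxymethoxy)phenyl]magnesium bromide | COCOc1ccc([Mg]Br)c(OCOC)c1 | intermediate
10 | (2R)-6-bromo-4-[2,4-bis(methoxymethoxy)phenyl]-2-[4-(methoxymethoxy)phenyl]-3,4-dihydro-2H-chromen-4-ol (both C4 epimers) | COCOc1ccc(C2(O)C[C@H](c3ccc(OCOC)cc3)Oc3ccc(Br)cc32)c(OCOC)c1 | intermediate
11 | (2R)-6-bromo-4-[2,4-bis(methoxymethoxy)phenyl]-2-[4-(methoxymethoxy)phenyl]-2H-chromene | COCOc1ccc(C2=C[C@H](c3ccc(OCOC)cc3)Oc3ccc(Br)cc32)c(OCOC)c1 | intermediate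
12 | [(2R,3R)-5-bromo-2-[4-(methoxymethoxy)phenyl]-2,3-dihydro-1-benzofuran-3-yl][2,4-bis(methoxymethoxy)phenyl]methanone | Brc1ccc2c(c1)[C@@H](C(=O)c1ccc(OCOC)cc1OCOC)[C@H](c1ccc(OCOC)cc1)O2 | intermediate
13 | (E)-1-[2,4-bis(methoxymethoxy)phenyl]-3-[(2R,3R)-3-[2,4-bis(methoxymethoxy)benzoyl]-2-[4-(methoxymethoxy)phenyl]-2,3-dihydro-1-benzofuran-5-yl]prop-2-en-1-one | O=C(/C=C/c1ccc2c(c1)[C@@H](C(=O)c1ccc(OCOC)cc1OCOC)[C@H](c1ccc(OCOC)cc1)O2)c1ccc(OCOC)cc1OCOC | intermediate
14 | (E)-1-(2,4-dihydroxyphenyl)-3-[(2R,3R)-3-(2,4-dihydroxybenzoyl)-2-(4-hydroxyphenyl)-2,3-dihydro-1-benzofuran-5-yl]prop-2-en-1-one | O=C(/C=C/c1ccc2c(c1)[C@@H](C(=O)c1ccc(O)cc1O)[C@H](c1ccc(O)cc1)O2)c1ccc(O)cc1O | target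

**Total step count:** 7 steps.
**Longest linear sequence:** 5 steps (steps 3, 4, 5, 6, 7 from 6-bromochromone, or steps 1, 4, 5, 6, 7 from 4-bromoresorcinol).

**Steps most likely to fail**

Step 5 (bears the label). The exocyclic electron-rich aryl group may migrate in place of ring carbon C4a, the hydroxy iodane may close to an epoxide or be solvolysed, and the sulfonic acid released may strip MOM groups and expose phenols to the oxidant. The fallback uses the established oxidative contraction of flavanones and sets out from flavanone 8. Treatment with PhI(OAc)2 and catalytic H2SO4 in trimethyl orthoformate at room temperature should give, through the enol ether, anti iodination at C3 and the same shift of C4a, methyl (2R,3R)-5-bromo-2-[4-(methoxymethoxy)phenyl]-2,3-dihydro-1-benzofuran-3-carboxylate F1. Aminolysis with MeNH(OMe)·HCl and AlMe3 in CH2Cl2 would convert it into (2R,3R)-5-bromo-N-methoxy-2-[4-(methoxymethoxy)phenyl]-N-methyl-2,3-dihydro-1-benzofuran-3-carboxamide F2. Addition of arylmagnesium bromide 9, prepared from bromide 2 and Mg as in step 4, in THF at −20 °C would then give ketone 12, where the route is rejoined.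

Step 6. Oxidative addition into the aryl bromide, which is deactivated by the para ring oxygen, may be slower than thermal oligomerisation of the vinyl ketone, and prolonged heating with base invites enolisation at C3. The fallback sets out from bromide 12. A Stille coupling with tributyl(vinyl)stannane and Pd(PPh3)4 in toluene at 90 °C, run without base, should give [(2R,3R)-5-ethenyl-2-[4-(methoxymethoxy)phenyl]-2,3-dihydro-1-benzofuran-3-yl][2,4-bis(methoxymethoxy)phenyl]methanone F3. Cross-metathesis of this styrene with vinyl ketone 5, using second-generation Hoveyda–Grubbs catalyst in CH2Cl2 at 40 °C, would deliver the E-enone 13, where the route is rejoined.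

Step 4. The basic Grignard reagent may deprotonate C3 of the flavanone instead of adding to the carbonyl, and the enolate may expel the phenoxide, opening the ring with loss of material and of the C2 stereocenter. The fallback avoids carbonyl addition and sets out from flavanone 8. Tf2O and 2,6-di-tert-butyl-4-methylpyridine in CH2Cl2, a non-basic enol triflation, should give (2R)-6-bromo-2-[4-(methoxymethoxy)phenyl]-2H-chromen-4-yl trifluoromethanesulfonate F4. Its coupling partner is [2,4-bis(methoxymethoxy)phenyl]boronic acid F5, made from aryllithium 4 (generated from bromide 2 as in step 2) and B(OMe)3 with a mild aqueous acidic work-up. A Suzuki–Miyaura coupling of the two under Pd(PPh3)4 and K3PO4 in THF/H2O at room temperature should engage the alkenyl triflate ahead of the electron-rich aryl bromide. This gives chromene 11, where the route is rejoined.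

**Further compounds**
F1 | step 5 | methyl (2R,3R)-5-bromo-2-[4-(methoxymethoxy)phenyl]-2,3-dihydro-1-benzofuran-3-carboxylate | Brc1ccc2c(c1)[C@@H](C(=O)OC)[C@H](c1ccc(OCOC)cc1)O2
F2 | step 5 | (2R,3R)-5-bromo-N-methoxy-2-[4-(methoxymethoxy)phenyl]-N-methyl-2,3-dihydro-1-benzofuran-3-carboxamide | Brc1ccc2c(c1)[C@@H](C(=O)N(C)OC)[C@H](c1ccc(OCOC)cc1)O2
F3 | step 6 | [(2R,3R)-5-ethenyl-2-[4-(methoxymethoxy)phenyl]-2,3-dihydro-1-benzofuran-3-yl][2,4-bis(methoxymethoxy)phenyl]methanone | C=Cc1ccc2c(c1)[C@@H](C(=O)c1ccc(OCOC)cc1OCOC)[C@H](c1ccc(OCOC)cc1)O2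
F4 | step 4 | (2R)-6-bromo-2-[4-(methoxymethoxy)phenyl]-2H-chromen-4-yl trifluoromethanesulfonate | O=S(=O)(OC1=C[C@H](c2ccc(OCOC)cc2)Oc2ccc(Br)cc21)C(F)(F)F
F5 | step 4 | [2,4-bis(methoxymethoxy)phenyl]boronic acid | COCOc1ccc(B(O)O)c(OCOC)c1
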